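## Structural features

The target 32 is a trans-fused hydrindane (bicyclo[4.3.0]nonane). With hydrindane locants, ring B is the cyclopentanone C1–C2(=O)–C3–C3a–C7a and ring A the cyclohexane C3a–C4–C5–C6–C7–C7a; β is the face of H-7a, and H-3a is α. Ring B carries a β-[(1S)-1-acetoxyethyl] group at C1 and a β-[(2R)-2-methylbutanoyl]oxy group at C3, one on each side of the C2 ketone. Ring A carries an exocyclic methylene at C4, an axial α-[(2E)-3-methylpent-2-enoyl]oxy group at C5 and an equatorial β-isopropyl group at C7. Of the eight stereocentres, C1', C1, C7a and C7 form one contiguous run and C3, C3a, C7a a second that shares the ring fusion; C5 is insulated by sp2 C4 and CH2-6, and the eighth lies in the acyl chain. Fragile groups are the β-acetoxy ketone (E1cB loss of acetate through the C1 enolate), the α-acyloxy ketone (epimerisation or acyl shift at C3), the allylic ester beside a 1,1-disubstituted alkene, and the α-stereocentre of the 2-methylbutanoate. The real difficulty is the trans ring fusion with the stereocentres clustered around it, together with a late order of operations that puts three different acyl groups on three secondary oxygens without exposing the finished acyloxy ketone to base. The key step exploits the fact that ring A is a disguised cyclohexene: the fusion bond C3a–C7a and the bond C6–C7 are the two σ-bonds of a [4+2] adduct whose residual alkene is C4=C5 (methyl on C4) and whose dienophile substituent is a formyl group on C7. Because C1–C2–C3 tether dienophile to diene, one cycloaddition closes ring A and ring B together.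

## Logic of the disconnections

32 ⇒ 31 ⇒ 30. The acetate C–O bond is cut first and the silyl ether restored. Acetylation is placed last because it creates the E1cB-prone β-acetoxy ketone, so nothing basic may follow it. The forward steps must be a non-basic desilylation and a mild acetylation.

30 ⇒ 28 + 29, then 28 ⇒ 26 (via 27). The C3 ester C–O bond and then the C3–O bond are cut, leaving a plain α-methylene ketone. This removes a stereocentre and an acyl group. The forward step needs enolisation toward C3 rather than C1 and oxygen delivery to the β face.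

26 ⇒ 24 + 25. The C5 ester is cut. This acylation is done before the enolate chemistry so that only one free hydroxyl is ever present. The forward demand is that the enoate ester survives one equivalent of amide base at −78 °C.

24 ⇒ 22 (via 23) ⇒ 21. The methylene carbinol is traced back to the C4=C5 alkene through its α-epoxide, and the C2 ketone to a dimethyl ketal. The gain is that C5 becomes a simple alkene carbon. The forward demands are α-face epoxidation, removal of a proton from the C4 methyl group only, and a ketone mask that tolerates both a dioxirane and an amide base.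

21 ⇒ 20 ⇒ 19 ⇒ 18 ⇒ 17 ⇒ 16. The isopropyl group is reduced to a formyl group by cutting its two methyl C–C bonds (one made by olefination, one by a Grignard addition). The ketal is exchanged back for the dithiane between 20 and 19, because sulfur must leave before epoxidation and rhodium hydrogenation. The demand is a hydrogenation that spares the ring alkene.

16 ⇒ 13 (via 15 and 14). The bonds C3a–C7a and C6–C7 are cut together. Both rings and three stereocentres disappear, leaving an acyclic trienal whose only stereocentres are the adjacent pair C1/C1'. The forward step must be endo- and face-selective.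

13 ⇒ 12 ⇒ 10 + 3 (via 11). The formyl group is masked as a dioxolane and the C2–C3 bond is cut between a dithiane carbanion and an allylic bromide. This splits the chain into a chiral half and an achiral dienyl half. The forward step needs metalation of a hindered 2-substituted dithiane and clean attack at the primary carbon of 3.

10 ⇒ 9 ⇒ 6 + 7 (via 8). The C1–C2 bond is cut as the opening of a vinyl epoxide by an acyl-anion equivalent, so that both stereocentres come from one epoxide. The demand is direct attack at the allylic carbon with inversion.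

6 ⇒ 5 ⇒ 4, and 3 ⇒ 2 ⇒ 1. The epoxide goes back to a dienyl acetal and then to a commercial dienal, so that the enal carbons are present from the start and no olefin metathesis on a sulfur-containing substrate is needed. The bromide goes back to a commercial enynol. The demand on the epoxidation is regioselectivity for the distal alkene and control of the absolute face.

## Other disconnections considered

Alternative 1: The cut is the C3–C3a bond, with ring A kept as a preformed cyclohexanone. In the forward direction the keto aldehyde A1 enolises toward the ring CH2 that becomes C3a and adds to its tethered α-silyloxy aldehyde (enolexo aldol) to give the hydroxy hydrindanone A2.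
- In its favour: the step needs no metal, and it installs the C3 oxygen directly. On that point it is better than the chosen plan, which needs a separate enolate hydroxylation. The C4 ketone of A2 is a handle for methylenation and for α-oxygenation at C5 that is at least the equal of the alkene in 16.
- Against it: the ketone of A1 must enolise toward the more hindered side. The aldol is reversible, and A2 is a β-hydroxy ketone that can dehydrate. The new C3a centre is epimerisable, and the trans preference of such hydrindan-4-ones is expected to be small. C1 still lacks its side chain, which would need a later aldol at C1 beside the C3 oxygen with two stereocentres under weak control.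
- Comparison: the aldol forms one ring, one bond and two stereocentres by a reversible polar process. The chosen cycloaddition forms two rings, two bonds and three stereocentres irreversibly. A1 already needs two ring stereocentres made separately, so step economy is expected to be worse.

Alternative 2: The cut is the C4–C5 bond. In the forward direction the iodovinyl aldehyde A3 is converted with CrCl2 and catalytic NiCl2 (Nozaki–Hiyama–Kishi) into a vinylchromium species that adds to the aldehyde and gives the methylene carbinol A4.
- In its favour: it produces the exocyclic methylene and the C5 carbinol in a single, non-basic step and is chemoselective for an aldehyde over the C2 ketone. On this motif it is better than the chosen plan, which needs an epoxidation and an isomerisation.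
- Against it: the axial C5 alcohol is required, and a chair-like six-ring closure gives no clear reason to expect it. Chromium is used in excess. A3 is a trans-2,3-disubstituted cyclopentanone with four stereocentres, one of them (C7) on an acyclic arm, all to be set beforehand. The C1 side chain is again missing.
- Comparison: one ring and one stereocentre are formed. The stereochemical burden is moved to the synthesis of A3, whereas the chosen plan derives all ring stereocentres from one acyclic stereodiad. Mechanistically it is an organometallic carbonyl addition under weak substrate control, against a pericyclic step under double control.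

Alternative 3: The cut is the C1–C7a bond. In the forward direction the diazo diketone A5 gives, with Rh2(OAc)4, a rhodium carbenoid that inserts into the equatorial C–H bond of the ring CH2 next to the isopropyl carbon and gives the acetylcyclopentanone A6.
- In its favour: the step is catalytic, and insertion with retention into an equatorial C–H bond gives the trans fusion by geometry. A6 already carries both side-chain carbons at C1, so on this point it equals the chosen plan and is better than alternatives 1 and 2. The 1,3-dicarbonyl unit lets C1 settle into the β-configuration by equilibration.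
- Against it: the C–H bond lies on a CH2 flanked by two substituted carbons. An acceptor/acceptor carbenoid is not very discriminating, so insertion into silyl or isopropyl C–H bonds and Wolff rearrangement are conceivable. The acetyl group must later be reduced to the (S)-carbinol in the presence of the ring ketone, whereas the chosen plan sets C1' at the outset. A5 needs three preset stereocentres and a diazo transfer.
- Comparison: one ring and two stereocentres are formed. The ring A ketal is a handle comparable to that of alternative 1. Step economy is judged lower because ring A and its oxygenation must be built before the key step and C1' after it.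

Key step: step 9

Assumption: (2E)-3-methylpent-2-enoic acid 25 and (2R)-2-methylbutanoic acid 29 are taken as purchasable single isomers, and the C3 acyl group of 32 is read as the (2R)-2-methylbutanoate.

Check of the key-step structures: the stereodescriptors of 13 and 16 were traced atom by atom onto 32 (C1', C1, C3a, C7, C7a and both alkene geometries agree), so neither needs correction. What is changed is the order of the later operations, because a thioacetal cannot be carried through an epoxidation.

## Route

Step 1
Reactants: 1 (E)-3-methylpent-2-en-4-yn-1-ol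
Product: 2 (E)-3-methylpenta-2,4-dien-1-ol
Conditions: H2 (1 atm), Pd/CaCO3 poisoned with Pb(OAc)2 (Lindlar catalyst), quinoline, EtOAc, 0 °C, stopped after 1 equiv H2
Reagents that add atoms: none
Why: Lindlar semi-hydrogenation stops a terminal alkyne at the vinyl stage and leaves the existing trisubstituted (E)-alkene alone, so the geometry of the 2-methyl diene is fixed here.

Step 2
Reactants: 2 (E)-3-methylpenta-2,4-dien-1-ol
Product: 3 (E)-1-bromo-3-methylpenta-2,4-diene
Conditions: PBr3 (0.4 equiv), pyridine (cat.), Et2O, −10 °C; used at once without chromatography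
Reagents that add atoms: phosphorus tribromide, BrP(Br)Br
Why: Primary allylic alcohol to bromide through the phosphite ester (SN2 by bromide); low temperature and immediate use should limit allylic transposition of the sensitive dienyl bromide.

Step 3
Reactants: 4 (2E,4E)-hexa-2,4-dienal
Product: 5 2-[(1E,3E)-penta-1,3-dien-1-yl]-1,3-dioxolane
Conditions: HOCH2CH2OH, PPTS (cat.), toluene, reflux, Dean–Stark
Reagents that add atoms: ethane-1,2-diol, OCCO
Why: Acid-catalysed acetalisation with removal of water; the dioxolane masks the carbon that becomes the dienophile formyl group and inductively deactivates the neighbouring alkene for step 4.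

Step 4
Reactants: 5 2-[(1E,3E)-penta-1,3-dien-1-yl]-1,3-dioxolane
Product: 6 2-{(E)-2-[(2S,3S)-3-methyloxiran-2-yl]ethenyl}-1,3-dioxolane
Conditions: 1,2:4,5-di-O-isopropylidene-β-L-erythro-2,3-hexodiulo-2,6-pyranose (L-fructose-derived ketone, 30 mol%), KHSO5 (as 2KHSO5·KHSO4·K2SO4), K2CO3, Bu4NHSO4, MeCN/CH2(OMe)2/aq. Na2B4O7 buffer (pH 10.5), 0 °C
Reagents that add atoms: potassium peroxymonosulfate, [K+].[O-]S(=O)(=O)OO
Why: Shi asymmetric epoxidation of a conjugated diene through a spiro dioxirane transition state; the electrophilic dioxirane should take the methyl-substituted distal alkene rather than the acetal-deactivated one, and the L-configured ketone should give the (S,S)-epoxide of a trans-disubstituted alkene, which fixes C1' and (after inversion in step 5) C1.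

Step 5
Reactants: 7 1,3-dithiane; 6 2-{(E)-2-[(2S,3S)-3-methyloxiran-2-yl]ethenyl}-1,3-dioxolane
Product: 9 (2S,3R,4E)-5-(1,3-dioxolan-2-yl)-3-(1,3-dithian-2-yl)pent-4-en-2-ol, via 2-lithio-1,3-dithiane 8 (not isolated)
Conditions: 7, n-BuLi, THF, −30 °C; then 6, −78 → −20 °C; H2O
Reagents that add atoms: none
Why: Opening of a vinyl epoxide by a Corey–Seebach acyl-anion equivalent; the small unsubstituted anion should attack the activated allylic C–O carbon directly with inversion (giving 3R) rather than in conjugate fashion, the alkene terminus being blocked by the dioxolane, and the carbinol carbon keeps its S configuration.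

Step 6
Reactants: 9 (2S,3R,4E)-5-(1,3-dioxolan-2-yl)-3-(1,3-dithian-2-yl)pent-4-en-2-ol
Product: 10 2-[(1E,3R,4S)-4-(tert-butyldimethylsilyloxy)-3-(1,3-dithian-2-yl)pent-1-en-1-yl]-1,3-dioxolane
Conditions: TBSCl, imidazole, DMF, rt → 40 °C
Reagents that add atoms: tert-butyldimethylsilyl chloride, CC(C)(C)[Si](C)(C)Cl
Why: Silylation of a secondary alcohol with the chloride and an amine base (a silyl triflate would ionise the unsaturated acetal); the TBS ether should survive the organolithium, Grignard, ylide and amide-base steps that follow.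

Step 7
Reactants: 10 2-[(1E,3R,4S)-4-(tert-butyldimethylsilyloxy)-3-(1,3-dithian-2-yl)pent-1-en-1-yl]-1,3-dioxolane; 3 (E)-1-bromo-3-methylpenta-2,4-diene
Product: 12 2-[(1E,3R,4S)-4-(tert-butyldimethylsilyloxy)-3-{2-[(2E)-3-methylpenta-2,4-dien-1-yl]-1,3-dithian-2-yl}pent-1-en-1-yl]-1,3-dioxolane, via lithiated dithiane 11 (not isolated)
Conditions: t-BuLi, THF/HMPA (9:1), −78 °C; then 3, −78 → −40 °C; H2O
Reagents that add atoms: none
Why: Corey–Seebach alkylation of a 2-substituted dithiane; t-BuLi in THF/HMPA metalates hindered dithianes, HMPA keeps the γ-silyloxy carbanion from silyl migration to carbon, and the primary allylic bromide reacts by SN2, which creates the gem-disubstituted tether carbon without touching the two stereocentres.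

Step 8
Reactants: 12 2-[(1E,3R,4S)-4-(tert-butyldimethylsilyloxy)-3-{2-[(2E)-3-methylpenta-2,4-dien-1-yl]-1,3-dithian-2-yl}pent-1-en-1-yl]-1,3-dioxolane
Product: 13 (2E,4R,5S)-5-(tert-butyldimethylsilyloxy)-4-{2-[(2E)-3-methylpenta-2,4-dien-1-yl]-1,3-dithian-2-yl}hex-2-enal
Conditions: oxalic acid, THF/H2O, 0 °C → rt
Reagents that add atoms: water, O
Why: Hydrolysis of an α,β-unsaturated acetal through its stabilised oxocarbenium ion is fast under dilute acid that should leave the secondary TBS ether, the dithiane and the diene untouched; the (E)-enal is the thermodynamic geometry.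

Step 9
Reactants: 13 (2E,4R,5S)-5-(tert-butyldimethylsilyloxy)-4-{2-[(2E)-3-methylpenta-2,4-dien-1-yl]-1,3-dithian-2-yl}hex-2-enal
Product: 16 (1R,3aS,7S,7aS)-1-[(1S)-1-(tert-butyldimethylsilyloxy)ethyl]-4-methyl-1,3,3a,6,7,7a-hexahydrospiro[indene-2,2'-[1,3]dithiane]-7-carbaldehyde, via trienal iminium ion 14 (not isolated), via cycloadduct iminium ion 15 (not isolated)
Conditions: (2S,5S)-5-benzyl-2-tert-butyl-3-methylimidazolidin-4-one·CF3CO2H (20 mol%), MeCN/H2O (98:2), −20 → 4 °C
Reagents that add atoms: none
Why: The amine salt condenses with the formyl group of 13 to the (E)-iminium ion 14, whose lowered LUMO lets the enal alkene undergo a concerted, asynchronous [4+2] with the tethered 2-methyl diene, and hydrolysis of the cycloadduct iminium ion 15 releases 16 and the catalyst. The closest known reaction type is the imidazolidinone-catalysed intramolecular Diels–Alder reaction of deca-2,7,9-trienals to trans-fused bicyclo[4.3.0]nonene carbaldehydes. Ring B closes as a five-membered ring when the three-atom tether folds and the enal β-carbon bonds to the inner diene terminus (bond C7a–C3a), helped by the gem-disubstituted dithiane carbon (Thorpe–Ingold effect); ring A is the six-membered ring of the adduct, completed by the bond from the enal α-carbon to the diene CH2 terminus (bond C7–C6). C7 and C7a come out trans because addition is suprafacial on the (E)-enal. C3a follows from the endo transition state, in which the iminium carbon lies under the diene while the tether, trans to it on the alkene, is exo; this gives the trans ring fusion and an equatorial 7β-formyl group. The absolute sense at C7a rests on two elements that should agree: the existing C1 stereocentre reacts through the conformer whose C–H bond eclipses the enal, with the silyloxyethyl group turned away from the diene, and the benzyl group of the (2S,5S)-catalyst shields the opposite face of the iminium β-carbon. The step needs endo selectivity and π-face selectivity; the (E)-enal geometry with iminium activation secures the first, the allylic stereocentre and the matched catalyst the second.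

Step 10
Reactants: 16 (1R,3aS,7S,7aS)-1-[(1S)-1-(tert-butyldimethylsilyloxy)ethyl]-4-methyl-1,3,3a,6,7,7a-hexahydrospiro[indene-2,2'-[1,3]dithiane]-7-carbaldehyde
Product: 17 7β-(1-hydroxyethyl) analogue of 16 (both carbinol epimers)
Conditions: MeMgBr, THF, −78 → 0 °C; H2O
Reagents that add atoms: methylmagnesium bromide, C[Mg]Br
Why: Grignard addition to an aldehyde brings in the first isopropyl methyl group; the new carbinol centre is destroyed in step 11, so its configuration does not matter.

Step 11
Reactants: 17 7β-(1-hydroxyethyl) analogue of 16 (both carbinol epimers)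
Product: 18 7β-acetyl analogue of 16
Conditions: SO3·pyridine, DMSO, i-Pr2NEt, CH2Cl2, 0 °C
Reagents that add atoms: none
Why: Parikh–Doering (activated DMSO) oxidation of a secondary alcohol does not attack a thioacetal; the acetyl group stays equatorial at C7, which is also the thermodynamic position, so there is no drive to epimerise.

Step 12
Reactants: 18 7β-acetyl analogue of 16
Product: 19 7β-(prop-1-en-2-yl) analogue of 16
Conditions: Ph3PCH3Br, KO-t-Bu, THF, 0 °C → rt
Reagents that add atoms: methyltriphenylphosphonium bromide, C[P+](c1ccccc1)(c1ccccc1)c1ccccc1.[Br-]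
Why: Wittig methylenation of a methyl ketone with the unstabilised ylide supplies the second isopropyl carbon as an isopropenyl group.

Step 13
Reactants: 19 7β-(prop-1-en-2-yl) analogue of 16
Product: 20 trans-fused 1β-[(1S)-1-(tert-butyldimethylsilyloxy)ethyl]-2,2-dimethoxy-4-methyl-7β-(prop-1-en-2-yl)-2,3,3a,6,7,7a-hexahydro-1H-indene
Conditions: PhI(OCOCF3)2, MeOH, 0 °C, 10 min; then aq. NaHCO3
Reagents that add atoms: methanol, CO
Why: Oxidative dethioacetalisation with a diacyloxyiodobenzene: sulfur is oxidised far faster than an unactivated alkene and the thionium ion is captured twice by methanol, so the dithiane is exchanged directly for a dimethyl ketal; the exchange removes sulfur before the rhodium and dioxirane steps and keeps C2 masked against the amide base of step 16.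

Step 14
Reactants: 20 trans-fused 1β-[(1S)-1-(tert-butyldimethylsilyloxy)ethyl]-2,2-dimethoxy-4-methyl-7β-(prop-1-en-2-yl)-2,3,3a,6,7,7a-hexahydro-1H-indene
Product: 21 trans-fused 1β-[(1S)-1-(tert-butyldimethylsilyloxy)ethyl]-2,2-dimethoxy-4-methyl-7β-(propan-2-yl)-2,3,3a,6,7,7a-hexahydro-1H-indene
Conditions: H2 (1 atm), RhCl(PPh3)3 (5 mol%), toluene/EtOH (1:1), rt
Reagents that add atoms: none
Why: Homogeneous hydrogenation with RhCl(PPh3)3 reduces a 1,1-disubstituted alkene and should leave the trisubstituted ring alkene, the usual selectivity of this catalyst for an isopropenyl group beside a ring alkene.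

Step 15
Reactants: 21 trans-fused 1β-[(1S)-1-(tert-butyldimethylsilyloxy)ethyl]-2,2-dimethoxy-4-methyl-7β-(propan-2-yl)-2,3,3a,6,7,7a-hexahydro-1H-indene
Product: 22 4α,5α-epoxide of 21
Conditions: 1,2:4,5-di-O-isopropylidene-β-L-erythro-2,3-hexodiulo-2,6-pyranose (30 mol%), KHSO5 (as 2KHSO5·KHSO4·K2SO4), K2CO3, Bu4NHSO4, MeCN/CH2(OMe)2/aq. Na2B4O7 buffer (pH 10.5), 0 °C
Reagents that add atoms: potassium peroxymonosulfate, [K+].[O-]S(=O)(=O)OO
Why: Shi epoxidation of a trisubstituted cyclic alkene under reagent control: ring A alone is nearly symmetric toward the two faces, so the L-configured ketone is used because its spiro transition state places oxygen on the α face of this alkene, and the C3 methylene, which lies on the β side next to the C4 methyl group, should bias the substrate the same way.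

Step 16
Reactants: 22 4α,5α-epoxide of 21
Product: 24 trans-fused 5α-hydroxy-1β-[(1S)-1-(tert-butyldimethylsilyloxy)ethyl]-4-methylidene-7β-(propan-2-yl)octahydro-2H-inden-2-one, via allylic alcohol ketal 23 (not isolated)
Conditions: Et2NH, n-BuLi, Et2O, 0 °C → reflux; H2O; crude, oxalic acid, THF/H2O, rt
Reagents that add atoms: water, O
Why: Base-promoted isomerisation of an epoxide to an allylic alcohol: the lithium amide removes a proton syn to the epoxide oxygen from the least hindered β-carbon, the C4 methyl group, in preference to the tertiary H-3a or the C6 methylene, so the C4–O bond opens and the C5 oxygen keeps its α (axial) configuration, as is known for 1-methylcyclohexene-type oxides; dilute acid then hydrolyses the dimethyl ketal, the carbonyl oxygen coming from water.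

Step 17
Reactants: 24 trans-fused 5α-hydroxy-1β-[(1S)-1-(tert-butyldimethylsilyloxy)ethyl]-4-methylidene-7β-(propan-2-yl)octahydro-2H-inden-2-one; 25 (2E)-3-methylpent-2-enoic acid
Product: 26 trans-fused 1β-[(1S)-1-(tert-butyldimethylsilyloxy)ethyl]-4-methylidene-2-oxo-7β-(propan-2-yl)octahydro-1H-inden-5α-yl (2E)-3-methylpent-2-enoate
Conditions: 25, EDC·HCl, DMAP, CH2Cl2, 0 °C → rt
Reagents that add atoms: none
Why: Steglich esterification acylates the axial allylic alcohol with retention at C5; carbodiimide activation without a strong amine base should avoid deconjugation or E/Z scrambling of the β,β-disubstituted enoic acid.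

Step 18
Reactants: 26 trans-fused 1β-[(1S)-1-(tert-butyldimethylsilyloxy)ethyl]-4-methylidene-2-oxo-7β-(propan-2-yl)octahydro-1H-inden-5α-yl (2E)-3-methylpent-2-enoate
Product: 28 3β-hydroxy derivative of 26, via potassium enolate 27 (not isolated)
Conditions: KN(SiMe3)2 (1.1 equiv), THF, −78 °C; 2-(phenylsulfonyl)-3-phenyloxaziridine, −78 °C; AcOH
Reagents that add atoms: 2-(phenylsulfonyl)-3-phenyloxaziridine, O=S(=O)(c1ccccc1)N1OC1c1ccccc1
Why: Kinetic deprotonation takes the unhindered C3 methylene rather than the branched C1 methine (so no β-elimination of the silyloxy group) and is faster than γ-deprotonation of the enoate; oxygen transfer from the Davis oxaziridine should occur on the β face, where the forming C–O bond is staggered with respect to the substituents of C3a, whereas α attack would eclipse the axial C3a–H bond (torsional steering).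

Step 19
Reactants: 28 3β-hydroxy derivative of 26; 29 (2R)-2-methylbutanoic acid
Product: 30 3β-[(2R)-2-methylbutanoyl]oxy derivative of 26
Conditions: 29, EDC·HCl, DMAP (cat.), CH2Cl2, 0 °C
Reagents that add atoms: none
Why: Steglich esterification of the α-ketol at 0 °C with only catalytic DMAP keeps the C3 centre and the α-stereocentre of the acid from epimerising.

Step 20
Reactants: 30 3β-[(2R)-2-methylbutanoyl]oxy derivative of 26
Product: 31 1β-[(1S)-1-hydroxyethyl] analogue of 30 (free secondary alcohol)
Conditions: HF·pyridine, THF/pyridine, 0 °C → rt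
Reagents that add atoms: none
Why: Fluoride-mediated desilylation under buffered acidic conditions avoids the basicity of ammonium fluorides, which could cause acyl migration or retro-aldol cleavage of the β-hydroxy ketone.

Step 21
Reactants: 31 1β-[(1S)-1-hydroxyethyl] analogue of 30 (free secondary alcohol)
Product: 32 (1R,3R,3aS,5S,7R,7aR)-1-[(1S)-1-acetoxyethyl]-4-methylidene-3-{[(2R)-2-methylbutanoyl]oxy}-2-oxo-7-(propan-2-yl)octahydro-1H-inden-5-yl (2E)-3-methylpent-2-enoate
Conditions: Ac2O, pyridine, CH2Cl2, 0 °C → rt
Reagents that add atoms: acetic anhydride, CC(=O)OC(C)=O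
Why: Acetylation with pyridine as the only base is mild enough that the newly formed β-acetoxy ketone should not undergo E1cB elimination; it is the last step so that this unit meets no further reagent.

## Compound list

1 | (E)-3-methylpent-2-en-4-yn-1-ol | C#C/C(C)=C/CO | starting material
2 | (E)-3-methylpenta-2,4-dien-1-ol | C=C/C(C)=C/CO | intermediate
3 | (E)-1-bromo-3-methylpenta-2,4-diene | C=C/C(C)=C/CBr | intermediate
4 | (2E,4E)-hexa-2,4-dienal | C/C=C/C=C/C=O | starting material
5 | 2-[(1E,3E)-penta-1,3-dien-1-yl]-1,3-dioxolane | C/C=C/C=C/C1OCCO1 | intermediate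
6 | 2-{(E)-2-[(2S,3S)-3-methyloxiran-2-yl]ethenyl}-1,3-dioxolane | C[C@@H]1O[C@H]1/C=C/C1OCCO1 | intermediate
7 | 1,3-dithiane | C1CSCSC1 | starting material
8 | 2-lithio-1,3-dithiane | [Li]C1SCCCS1 | intermediate
9 | (2S,3R,4E)-5-(1,3-dioxolan-2-yl)-3-(1,3-dithian-2-yl)pent-4-en-2-ol | O1CCOC1/C=C/[C@H]([C@H](C)O)C1SCCCS1 | intermediate
10 | 2-[(1E,3R,4S)-4-(tert-butyldimethylsilyloxy)-3-(1,3-dithian-2-yl)pent-1-en-1-yl]-1,3-dioxolane | O1CCOC1/C=C/[C@H]([C@H](C)O[Si](C)(C)C(C)(C)C)C1SCCCS1 | intermediate
11 | 2-lithio derivative of 10 (lithium on the dithiane carbon) | O1CCOC1/C=C/[C@H]([C@H](C)O[Si](C)(C)C(C)(C)C)C1([Li])SCCCS1 | intermediate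
12 | 2-[(1E,3R,4S)-4-(tert-butyldimethylsilyloxy)-3-{2-[(2E)-3-methylpenta-2,4-dien-1-yl]-1,3-dithian-2-yl}pent-1-en-1-yl]-1,3-dioxolane | O1CCOC1/C=C/[C@H]([C@H](C)O[Si](C)(C)C(C)(C)C)C1(SCCCS1)C/C=C(\C)C=C | intermediate
13 | (2E,4R,5S)-5-(tert-butyldimethylsilyloxy)-4-{2-[(2E)-3-methylpenta-2,4-dien-1-yl]-1,3-dithian-2-yl}hex-2-enal (the dithiane-tethered (2E,7E)-8-methyldeca-2,7,9-trienal) | O=C/C=C/[C@H]([C@H](C)O[Si](C)(C)C(C)(C)C)C1(SCCCS1)C/C=C(\C)C=C | intermediate
14 | iminium trifluoroacetate of 13 with (2S,5S)-5-benzyl-2-tert-butyl-3-methylimidazolidin-4-one | CN1C(=O)[C@H](Cc2ccccc2)[N+](=C/C=C/[C@H]([C@H](C)O[Si](C)(C)C(C)(C)C)C2(SCCCS2)C/C=C(\C)C=C)[C@@H]1C(C)(C)C.[O-]C(=O)C(F)(F)F | intermediate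
15 | iminium trifluoroacetate of 16 with the same amine | CC=1[C@@H]2[C@H]([C@H]([C@H](C)O[Si](C)(C)C(C)(C)C)C3(SCCCS3)C2)[C@@H](C=[N+]3[C@H](C(C)(C)C)N(C)C(=O)[C@@H]3Cc3ccccc3)CC1.[O-]C(=O)C(F)(F)F | intermediate
16 | (1R,3aS,7S,7aS)-1-[(1S)-1-(tert-butyldimethylsilyloxy)ethyl]-4-methyl-1,3,3a,6,7,7a-hexahydrospiro[indene-2,2'-[1,3]dithiane]-7-carbaldehyde (trans-fused; 1β side chain, 7β formyl, H-3a α, H-7a β) | CC=1[C@@H]2[C@H]([C@H]([C@H](C)O[Si](C)(C)C(C)(C)C)C3(SCCCS3)C2)[C@@H](C=O)CC1 | intermediate
17 | 1-{1β-[(1S)-1-(tert-butyldimethylsilyloxy)ethyl]-4-methyl-1,3,3a,6,7,7a-hexahydrospiro[indene-2,2'-[1,3]dithian]-7β-yl}ethan-1-ol (ring stereocentres as in 16, both carbinol epimers) | CC=1[C@@H]2[C@H]([C@H]([C@H](C)O[Si](C)(C)C(C)(C)C)C3(SCCCS3)C2)[C@@H](C(C)O)CC1 | intermediate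
18 | 1-{1β-[(1S)-1-(tert-butyldimethylsilyloxy)ethyl]-4-methyl-1,3,3a,6,7,7a-hexahydrospiro[indene-2,2'-[1,3]dithian]-7β-yl}ethan-1-one (ring stereocentres as in 16) | CC=1[C@@H]2[C@H]([C@H]([C@H](C)O[Si](C)(C)C(C)(C)C)C3(SCCCS3)C2)[C@@H](C(C)=O)CC1 | intermediate
19 | 1β-[(1S)-1-(tert-butyldimethylsilyloxy)ethyl]-4-methyl-7β-(prop-1-en-2-yl)-1,3,3a,6,7,7a-hexahydrospiro[indene-2,2'-[1,3]dithiane] (ring stereocentres as in 16) | CC=1[C@@H]2[C@H]([C@H]([C@H](C)O[Si](C)(C)C(C)(C)C)C3(SCCCS3)C2)[C@@H](C(C)=C)CC1 | intermediate
20 | trans-fused 1β-[(1S)-1-(tert-butyldimethylsilyloxy)ethyl]-2,2-dimethoxy-4-methyl-7β-(prop-1-en-2-yl)-2,3,3a,6,7,7a-hexahydro-1H-indene (H-3a α, H-7a β) | CC=1[C@@H]2[C@H]([C@H]([C@H](C)O[Si](C)(C)C(C)(C)C)C(OC)(OC)C2)[C@@H](C(C)=C)CC1 | intermediate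
21 | trans-fused 1β-[(1S)-1-(tert-butyldimethylsilyloxy)ethyl]-2,2-dimethoxy-4-methyl-7β-(propan-2-yl)-2,3,3a,6,7,7a-hexahydro-1H-indene | CC=1[C@@H]2[C@H]([C@H]([C@H](C)O[Si](C)(C)C(C)(C)C)C(OC)(OC)C2)[C@@H](C(C)C)CC1 | intermediate
22 | trans-fused 4α,5α-epoxy-1β-[(1S)-1-(tert-butyldimethylsilyloxy)ethyl]-2,2-dimethoxy-4β-methyl-7β-(propan-2-yl)octahydro-1H-indene | C[C@@]14[C@@H]2[C@H]([C@H]([C@H](C)O[Si](C)(C)C(C)(C)C)C(OC)(OC)C2)[C@@H](C(C)C)C[C@@H]1O4 | intermediate
23 | trans-fused 1β-[(1S)-1-(tert-butyldimethylsilyloxy)ethyl]-2,2-dimethoxy-4-methylidene-7β-(propan-2-yl)octahydro-1H-inden-5α-ol | C=C1[C@@H]2[C@H]([C@H]([C@H](C)O[Si](C)(C)C(C)(C)C)C(OC)(OC)C2)[C@@H](C(C)C)C[C@@H]1O | intermediate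
24 | trans-fused 5α-hydroxy-1β-[(1S)-1-(tert-butyldimethylsilyloxy)ethyl]-4-methylidene-7β-(propan-2-yl)octahydro-2H-inden-2-one | C=C1[C@@H]2[C@H]([C@H]([C@H](C)O[Si](C)(C)C(C)(C)C)C(=O)C2)[C@@H](C(C)C)C[C@@H]1O | intermediate
25 | (2E)-3-methylpent-2-enoic acid | CC/C(C)=C/C(=O)O | starting material
26 | trans-fused 1β-[(1S)-1-(tert-butyldimethylsilyloxy)ethyl]-4-methylidene-2-oxo-7β-(propan-2-yl)octahydro-1H-inden-5α-yl (2E)-3-methylpent-2-enoate | C=C1[C@@H]2[C@H]([C@H]([C@H](C)O[Si](C)(C)C(C)(C)C)C(=O)C2)[C@@H](C(C)C)C[C@@H]1OC(=O)/C=C(\C)CC | intermediate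
27 | potassium C2(O)=C3 enolate of 26 | C=C1[C@@H]2[C@H]([C@H]([C@H](C)O[Si](C)(C)C(C)(C)C)C([O-])=C2)[C@@H](C(C)C)C[C@@H]1OC(=O)/C=C(\C)CC.[K+] | intermediate
28 | 3β-hydroxy derivative of 26 (α-ketol, 3-OH cis to H-7a) | C=C1[C@@H]2[C@H]([C@H]([C@H](C)O[Si](C)(C)C(C)(C)C)C(=O)[C@@H]2O)[C@@H](C(C)C)C[C@@H]1OC(=O)/C=C(\C)CC | intermediate
29 | (2R)-2-methylbutanoic acid | CC[C@@H](C)C(=O)O | starting material
30 | trans-fused 1β-[(1S)-1-(tert-butyldimethylsilyloxy)ethyl]-4-methylidene-3β-{[(2R)-2-methylbutanoyl]oxy}-2-oxo-7β-(propan-2-yl)octahydro-1H-inden-5α-yl (2E)-3-methylpent-2-enoate | C=C1[C@@H]2[C@H]([C@H]([C@H](C)O[Si](C)(C)C(C)(C)C)C(=O)[C@@H]2OC(=O)[C@H](C)CC)[C@@H](C(C)C)C[C@@H]1OC(=O)/C=C(\C)CC | intermediate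
31 | trans-fused 1β-[(1S)-1-hydroxyethyl]-4-methylidene-3β-{[(2R)-2-methylbutanoyl]oxy}-2-oxo-7β-(propan-2-yl)octahydro-1H-inden-5α-yl (2E)-3-methylpent-2-enoate | C=C1[C@@H]2[C@H]([C@H]([C@H](C)O)C(=O)[C@@H]2OC(=O)[C@H](C)CC)[C@@H](C(C)C)C[C@@H]1OC(=O)/C=C(\C)CC | intermediate
32 | (1R,3R,3aS,5S,7R,7aR)-1-[(1S)-1-acetoxyethyl]-4-methylidene-3-{[(2R)-2-methylbutanoyl]oxy}-2-oxo-7-(propan-2-yl)octahydro-1H-inden-5-yl (2E)-3-methylpent-2-enoate (CNP0289166.2) | C=C1[C@@H]2[C@H]([C@H]([C@H](C)OC(C)=O)C(=O)[C@@H]2OC(=O)[C@H](C)CC)[C@@H](C(C)C)C[C@@H]1OC(=O)/C=C(\C)CC | target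

## Step count and least certain steps

Total: 21 steps. Longest linear sequence: 19 steps (4 → 32, steps 3–21). The two-step bromide branch (steps 1–2) joins at step 7.

Step 9 (key step). Three processes could interfere:
- γ-Deprotonation of iminium ion 14 to a dienamine; the γ-carbon is the tertiary C4 stereocentre, so this would epimerise it or move the alkene out of conjugation.
- Slow condensation of the γ-branched enal with the bulky amine.
- Erosion of endo selectivity.

The fallback drops covalent amine activation. From 13, the formyl oxygen is complexed with Me2AlCl (CH2Cl2, −78 °C), a Lewis-acid-promoted intramolecular Diels–Alder reaction in which face selectivity rests on the C4 stereocentre alone (hydrogen-eclipsed conformer) and endo selectivity on the (E)-enal. It sets out from 13 and returns at 16 without new compounds.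

Step 4. The dioxirane may also attack the acetal-bearing alkene or both alkenes, the enantioselectivity on a small diene may be moderate, and the vinyl epoxide may open during isolation. The fallback builds the stereodiad from an allylic alcohol, where titanium–tartrate delivery fixes both position and face:
- (E)-but-2-en-1-ol F1 is epoxidised (Ti(O-i-Pr)4, L-(+)-diisopropyl tartrate, t-BuOOH, 4 Å sieves, CH2Cl2, −20 °C) to [(2S,3S)-3-methyloxiran-2-yl]methanol F2.
- F2 is oxidised (SO3·pyridine, DMSO, i-Pr2NEt) to (2R,3S)-3-methyloxirane-2-carbaldehyde F3 and methylenated (Ph3P=CH2) to (2S,3S)-2-methyl-3-vinyloxirane F4, which is volatile and handled in solution.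
- Anion 8, made from 7, opens F4 at the allylic carbon to (2S,3R)-3-(1,3-dithian-2-yl)pent-4-en-2-ol F5, which is silylated (TBSCl, imidazole) to its TBS ether F6.
- Cross-metathesis of F6 with 2-vinyl-1,3-dioxolane (second-generation Hoveyda–Grubbs catalyst RuCl2(H2IMes)(=CH-C6H4-2-O-i-Pr), CH2Cl2, 40 °C) gives 10.

This fallback sets out from 7 and returns at 10.

Step 7. Metalation of the hindered, α-branched dithiane may be incomplete, and the ambident dienyl bromide may react through its remote terminus, which would scramble the geometry of the trisubstituted alkene; the bromide may also decompose before it reacts. The fallback separates C–C bond formation from diene construction: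
- Anion 11, from 10, is alkylated with 1-bromobut-2-yne to the but-2-ynyl dithiane F7.
- Hydrozirconation with Cp2Zr(H)Cl (zirconium on the methyl-bearing alkyne carbon, syn addition) followed by coupling with vinyl bromide (Pd(PPh3)4, ZnCl2; Negishi coupling) gives the (E)-diene 12.

It sets out from 10 and returns at 12.

Step 15. Face selectivity may be poor if the substrate's own bias opposes the chiral ketone, or conversion may be slow on a hindered alkene. The fallback accepts the other face and corrects C5 by inversion:
- From 21, the D-fructose-derived enantiomer of the ketone (same conditions) gives the 4β,5β-epoxide F8.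
- The procedure of step 16 gives the 5β-alcohol ketal F9 and then the 5β-hydroxy ketone F10.
- Mitsunobu esterification of F10 with 25 (PPh3, diisopropyl azodicarboxylate, toluene, 0 °C) installs the enoate with inversion and gives 26.

It sets out from 21 and returns at 26.

Step 18. Oxygen transfer may occur from the α face if steric shielding by the C4 methylene outweighs torsional control, and enolisation could stray toward C1 or the enoate. If the 3α-alcohol F11 (the C3 epimer of 28) is formed, Mitsunobu esterification with 29 (PPh3, diisopropyl azodicarboxylate) would displace the activated α-ketol oxygen with inversion and give 30 directly. It sets out from 26 and returns at 30.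

## Further compounds

F1 | step 4 | (E)-but-2-en-1-ol | C/C=C/CO
F2 | step 4 | [(2S,3S)-3-methyloxiran-2-yl]methanol | C[C@@H]1O[C@H]1CO
F3 | step 4 | (2R,3S)-3-methyloxirane-2-carbaldehyde | C[C@@H]1O[C@H]1C=O
F4 | step 4 | (2S,3S)-2-methyl-3-vinyloxirane | C[C@@H]1O[C@H]1C=C
F5 | step 4 | (2S,3R)-3-(1,3-dithian-2-yl)pent-4-en-2-ol | C=C[C@H]([C@H](C)O)C1SCCCS1
F6 | step 4 | tert-butyl{[(2S,3R)-3-(1,3-dithian-2-yl)pent-4-en-2-yl]oxy}dimethylsilane | C=C[C@H]([C@H](C)O[Si](C)(C)C(C)(C)C)C1SCCCS1
F7 | step 7 | 2-[(1E,3R,4S)-3-[2-(but-2-yn-1-yl)-1,3-dithian-2-yl]-4-(tert-butyldimethylsilyloxy)pent-1-en-1-yl]-1,3-dioxolane | O1CCOC1/C=C/[C@H]([C@H](C)O[Si](C)(C)C(C)(C)C)C1(SCCCS1)CC#CC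
F0 | step 9 | none | none
F8 | step 15 | 4β,5β-epoxide of 21 | C[C@]14[C@@H]2[C@H]([C@H]([C@H](C)O[Si](C)(C)C(C)(C)C)C(OC)(OC)C2)[C@@H](C(C)C)C[C@H]1O4
F9 | step 15 | 5β-epimer of 23 | C=C1[C@@H]2[C@H]([C@H]([C@H](C)O[Si](C)(C)C(C)(C)C)C(OC)(OC)C2)[C@@H](C(C)C)C[C@H]1O
F10 | step 15 | 5β-epimer of 24 | C=C1[C@@H]2[C@H]([C@H]([C@H](C)O[Si](C)(C)C(C)(C)C)C(=O)C2)[C@@H](C(C)C)C[C@H]1O
F11 | step 18 | 3α-epimer of 28 | C=C1[C@@H]2[C@H]([C@H]([C@H](C)O[Si](C)(C)C(C)(C)C)C(=O)[C@H]2O)[C@@H](C(C)C)C[C@@H]1OC(=O)/C=C(\C)CC
A1 | alternative 1 | 3-[3-oxo-2-(triethylsilyloxy)propyl]-4-(propan-2-yl)cyclohexan-1-one (configuration as in the SMILES) | O=C1C[C@H](C[C@@H](O[Si](CC)(CC)CC)C=O)[C@@H](C(C)C)CC1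
A2 | alternative 1 | trans-fused 3-hydroxy-7-(propan-2-yl)-2-(triethylsilyloxy)octahydro-4H-inden-4-one | O=C1[C@@H]2[C@H](C[C@@H](O[Si](CC)(CC)CC)[C@@H]2O)[C@@H](C(C)C)CC1
A3 | alternative 2 | 3-[2-(tert-butyldimethylsilyloxy)-5-(1-iodoethenyl)-3-oxocyclopentyl]-4-methylpentanal (trans-disubstituted cyclopentanone, configuration as in the SMILES) | C=C(I)[C@@H]1[C@H](CC(=O)[C@@H]1O[Si](C)(C)C(C)(C)C)[C@@H](C(C)C)CC=O
A4 | alternative 2 | trans-fused 3-(tert-butyldimethylsilyloxy)-5-hydroxy-4-methylidene-7-(propan-2-yl)octahydro-2H-inden-2-one | C=C1[C@@H]2[C@H](CC(=O)[C@@H]2O[Si](C)(C)C(C)(C)C)[C@@H](C(C)C)C[C@@H]1O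
A5 | alternative 3 | 1-(tert-butyldimethylsilyloxy)-3-diazo-1-[8-(propan-2-yl)-1,4-dioxaspiro[4.5]decan-6-yl]pentane-2,4-dione (configuration as in the SMILES) | C12(OCCO1)[C@@H]([C@@H](O[Si](C)(C)C(C)(C)C)C(=O)C(=[N+]=[N-])C(C)=O)C[C@@H](C(C)C)CC2
A6 | alternative 3 | trans-fused 1-acetyl-3-(tert-butyldimethylsilyloxy)-7-(propan-2-yl)hexahydrospiro[indene-4,2'-[1,3]dioxolan]-2-one | C12(OCCO1)[C@@H]3[C@H]([C@H](C(C)=O)C(=O)[C@@H]3O[Si](C)(C)C(C)(C)C)[C@@H](C(C)C)CC2
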